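**Strategy.** The C-2 ketone and C-5 carbinol of the cyclohexenone ring (C-1 = farnesyl-bearing epoxide carbon, C-6 = epoxide CH) are para-related and flank the C-3=C-4 alkene. This 1,4-dioxygenation maps onto the α,α′-carbons of a 2-methoxyfuran, and C-3/C-4 onto an alkyne. A furan–alkyne Diels–Alder reaction of 4-farnesyl-2-methoxyfuran with methyl propiolate forms C-2–C-3 and C-4–C-5 at once; spontaneous opening of the oxa-bridge gives a hydroquinone monomethyl ether with both oxygens differentiated and all four substituents placed. Oxidative dearomatisation to the quinone monoketal, asymmetric nucleophilic epoxidation and a regio- and stereoselective carbonyl reduction then deliver the epoxyquinol.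

Key step: step 4

Remark: farnesyl = (2E,6E)-3,7,11-trimethyldodeca-2,6,10-trien-1-yl; the bicyclic compounds are numbered C-1 (farnesyl-bearing epoxide carbon), C-2 (ketone), C-3, C-4, C-5, C-6 (epoxide CH), O-7 throughout; 4-bromofuran-2(5H)-one is taken as commercially available; the sense of induction in step 7 is not asserted for either of the pseudoenantiomeric cinchona salts.

Step 1
Reactants: 1 4-bromofuran-2(5H)-one
Product: 2 4-(tributylstannyl)furan-2(5H)-one
Conditions: (Bu3Sn)2, Pd(PPh3)4 (5 mol %), toluene, 100 °C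
Reagents that add atoms: hexabutylditin, CCCC[Sn](CCCC)(CCCC)[Sn](CCCC)(CCCC)CCCC
Why: Palladium-catalysed stannylation of a vinyl bromide with a distannane (oxidative addition of the C4–Br bond to zerovalent palladium, Sn–Sn transmetalation, reductive elimination) is a standard entry to β-stannyl butenolides and creates no stereocentre.

Step 2
Reactants: 2 4-(tributylstannyl)furan-2(5H)-one, 3 (2E,6E)-farnesyl bromide
Product: 4 4-farnesylfuran-2(5H)-one
Conditions: tris(dibenzylideneacetone)dipalladium Pd2(dba)3 (2.5 mol %), AsPh3 (10 mol %), THF, 50 °C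
Reagents that add atoms: none
Why: Stille coupling of the vinylstannane with the allylic bromide should join butenolide C4 to the primary allyl terminus through an η3-allylpalladium intermediate that keeps the (2E) geometry, the arsine ligand speeding transmetalation of the electron-poor stannane.

Step 3
Reactants: 4 4-farnesylfuran-2(5H)-one
Product: 6 4-farnesyl-2-methoxyfuran, via potassium furanolate 5 (not isolated)
Conditions: KN(SiMe3)2, THF–DMPU, −78 °C; then MeOSO2CF3, −78 → −40 °C; basic work-up, used crude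
Reagents that add atoms: methyl trifluoromethanesulfonate, COS(=O)(=O)C(F)(F)F
Why: Deprotonation at the oxygen-bearing C5 gives the aromatic ambident furanolate 5, and a hard methylating agent in a dipolar medium should alkylate it on oxygen (enolate O-alkylation, the alkyl counterpart of the silylation of butenolides to 2-silyloxyfurans), giving the acid-sensitive methoxyfuran.

Step 4
Reactants: 6 4-farnesyl-2-methoxyfuran, 7 methyl propiolate
Product: 9 methyl 4-farnesyl-5-hydroxy-2-methoxybenzoate, via oxanorbornadiene cycloadduct 8 (not isolated)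
Conditions: methyl propiolate (1.5 equiv), toluene, 60 °C; then brief stirring with silica gel
Reagents that add atoms: none
Why: Normal-electron-demand [4+2] cycloaddition of the electron-rich furan diene (C2=C3–C4=C5) with the acetylenic ester gives the 1-methoxy-7-oxanorbornadiene 8, whose C1–O7 bond ionises with help from the methoxy group and which aromatises by loss of the C4 proton; the closest known reaction type is the Diels–Alder/ring-opening benzannulation of 2-alkoxyfurans with acetylenic esters to p-alkoxyphenols. The six-membered carbocycle is closed intermolecularly by a concerted, asynchronous suprafacial–suprafacial [4+2] addition in which the bond from furan C5 to the alkyne CH leads. No stereocentre survives, because the two bridgehead centres of racemic 8 are destroyed on aromatisation. The step needs regioselectivity (ester carbon bonded to the methoxy-bearing furan carbon), which the matched 2-methoxy and 4-alkyl donors secure by placing the largest HOMO coefficient on C5, so that C5 bonds to the electrophilic β-carbon of the propiolate. It also needs chemoselectivity for the furan over the three isolated trisubstituted alkenes, which do not react with methyl propiolate at this temperature.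

Step 5
Reactants: 9 methyl 4-farnesyl-5-hydroxy-2-methoxybenzoate
Product: 10 (4-farnesyl-5-hydroxy-2-methoxyphenyl)methanol
Conditions: LiAlH4, THF, 0 °C → rt; Rochelle salt work-up
Reagents that add atoms: none
Why: Lithium aluminium hydride reduction of the aryl ester to the benzylic alcohol (the phenol is carried as its aluminate) leaves the isolated trisubstituted alkenes untouched.

Step 6
Reactants: 10 (4-farnesyl-5-hydroxy-2-methoxyphenyl)methanol
Product: 11 2-farnesyl-5-(hydroxymethyl)-4,4-dimethoxycyclohexa-2,5-dien-1-one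
Conditions: PhI(OAc)2, MeOH, 0 °C
Reagents that add atoms: methanol, CO
Why: Oxidative dearomatisation of a p-methoxyphenol with a hypervalent iodine reagent in methanol adds methanol at the methoxy-bearing para carbon and gives the p-quinone monoketal, the ketone (future C-2) and ketal (future C-5) positions being fixed by the oxygen pattern from step 4.

Step 7
Reactants: 11 2-farnesyl-5-(hydroxymethyl)-4,4-dimethoxycyclohexa-2,5-dien-1-one
Product: 12 (1R,6S)-1-farnesyl-4-(hydroxymethyl)-5,5-dimethoxy-7-oxabicyclo[4.1.0]hept-3-en-2-one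
Conditions: tBuOOH (70 % aq.), N-benzylcinchoninium or N-benzylcinchonidinium chloride (10 mol %, pseudoenantiomer giving the (1R,6S) epoxide), 0.1 M aq. NaOH, toluene, 0 °C
Reagents that add atoms: tert-butyl hydroperoxide, CC(C)(C)OO
Why: In this Weitz–Scheffer nucleophilic epoxidation under chiral phase-transfer catalysis the tert-butylperoxide anion should add only to the unsubstituted β-carbon C-6 of the α-farnesyl enone (the other enone β-carbon C-4 is fully substituted and the side-chain alkenes are not electrophilic), and the cinchona-derived ion pair selects the enone face so that C-1 and C-6 are set together as the (1R,6S) cis-epoxide.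

Step 8
Reactants: 12 (1R,6S)-1-farnesyl-4-(hydroxymethyl)-5,5-dimethoxy-7-oxabicyclo[4.1.0]hept-3-en-2-one
Product: 13 [(1R,6S)-1-farnesyl-5,5-dimethoxy-2-oxo-7-oxabicyclo[4.1.0]hept-3-en-4-yl]methyl acetate
Conditions: Ac2O, pyridine, DMAP (cat.), CH2Cl2, 0 °C
Reagents that add atoms: acetic anhydride, CC(=O)OC(C)=O
Why: Nucleophile-catalysed acylation of the only hydroxyl group (primary, allylic) runs under non-acidic conditions that spare ketal and epoxide.

Step 9
Reactants: 13 [(1R,6S)-1-farnesyl-5,5-dimethoxy-2-oxo-7-oxabicyclo[4.1.0]hept-3-en-4-yl]methyl acetate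
Product: 14 [(1R,6S)-1-farnesyl-2,5-dioxo-7-oxabicyclo[4.1.0]hept-3-en-4-yl]methyl acetate
Conditions: Montmorillonite K10, wet CH2Cl2, rt
Reagents that add atoms: water, O
Why: Mild acid-catalysed ketal hydrolysis on the clay surface should unveil the C-5 ketone without opening the epoxide, cleaving the acetate or protonating the side-chain alkenes.

Step 10
Reactants: 14 [(1R,6S)-1-farnesyl-2,5-dioxo-7-oxabicyclo[4.1.0]hept-3-en-4-yl]methyl acetate
Product: 15 [(1R,5R,6R)-1-farnesyl-5-hydroxy-2-oxo-7-oxabicyclo[4.1.0]hept-3-en-4-yl]methyl acetate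
Conditions: NaBH4, CeCl3·7H2O, MeOH, −78 °C
Reagents that add atoms: none
Why: In this Luche 1,2-reduction under substrate control the C-5 carbonyl is flanked by the epoxide CH, whereas C-2 is shielded by the quaternary C-1 and deactivated by the β-alkyl group of its enone, so hydride should attack C-5 from the face opposite the epoxide oxygen and set (5R) with the hydroxyl cis to the epoxide, the acetate being inert at −78 °C.

**Compound list**

1 | 4-bromofuran-2(5H)-one | O=C1C=C(Br)CO1 | starting material
2 | 4-(tributylstannyl)furan-2(5H)-one | CCCC[Sn](CCCC)(CCCC)C1=CC(=O)OC1 | intermediate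
3 | (2E,6E)-farnesyl bromide, (2E,6E)-1-bromo-3,7,11-trimethyldodeca-2,6,10-triene | BrC/C=C(\C)CC/C=C(\C)CCC=C(C)C | starting material
4 | 4-farnesylfuran-2(5H)-one | O=C1C=C(C/C=C(\C)CC/C=C(\C)CCC=C(C)C)CO1 | intermediate
5 | potassium 4-farnesylfuran-2-olate (not isolated) | [K+].[O-]c1cc(C/C=C(\C)CC/C=C(\C)CCC=C(C)C)co1 | intermediate
6 | 4-farnesyl-2-methoxyfuran | COc1cc(C/C=C(\C)CC/C=C(\C)CCC=C(C)C)co1 | intermediate
7 | methyl propiolate (methyl prop-2-ynoate) | C#CC(=O)OC | starting material
8 | racemic methyl 5-farnesyl-1-methoxy-7-oxabicyclo[2.2.1]hepta-2,5-diene-2-carboxylate (not isolated) | COC(=O)C1=CC2OC1(OC)C=C2C/C=C(\C)CC/C=C(\C)CCC=C(C)C | intermediate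
9 | methyl 4-farnesyl-5-hydroxy-2-methoxybenzoate | COC(=O)c1cc(O)c(C/C=C(\C)CC/C=C(\C)CCC=C(C)C)cc1OC | intermediate
10 | (4-farnesyl-5-hydroxy-2-methoxyphenyl)methanol | OCc1cc(O)c(C/C=C(\C)CC/C=C(\C)CCC=C(C)C)cc1OC | intermediate
11 | 2-farnesyl-5-(hydroxymethyl)-4,4-dimethoxycyclohexa-2,5-dien-1-one | O=C1C=C(CO)C(OC)(OC)C=C1C/C=C(\C)CC/C=C(\C)CCC=C(C)C | intermediate
12 | (1R,6S)-1-farnesyl-4-(hydroxymethyl)-5,5-dimethoxy-7-oxabicyclo[4.1.0]hept-3-en-2-one | OCC1=CC(=O)[C@]2(C/C=C(\C)CC/C=C(\C)CCC=C(C)C)O[C@@H]2C1(OC)OC | intermediate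
13 | [(1R,6S)-1-farnesyl-5,5-dimethoxy-2-oxo-7-oxabicyclo[4.1.0]hept-3-en-4-yl]methyl acetate | CC(=O)OCC1=CC(=O)[C@]2(C/C=C(\C)CC/C=C(\C)CCC=C(C)C)O[C@@H]2C1(OC)OC | intermediate
14 | [(1R,6S)-1-farnesyl-2,5-dioxo-7-oxabicyclo[4.1.0]hept-3-en-4-yl]methyl acetate | CC(=O)OCC1=CC(=O)[C@]2(C/C=C(\C)CC/C=C(\C)CCC=C(C)C)O[C@@H]2C1=O | intermediate
15 | [(1R,5R,6R)-1-farnesyl-5-hydroxy-2-oxo-7-oxabicyclo[4.1.0]hept-3-en-4-yl]methyl acetate | CC(=O)OCC1=CC(=O)[C@]2(C/C=C(\C)CC/C=C(\C)CCC=C(C)C)O[C@@H]2[C@@H]1O | target

Total step count: 10. Longest linear sequence: 10 steps (1 → 15).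

**Steps most likely to fail**

1. Step 3. The ambident furanolate may be methylated on carbon (C-3 or C-5) instead of oxygen, or the methoxyfuran may revert to 4 by hydrolysis on work-up. Fallback, setting out from 4 and coming back at 9: soft enolisation (iPr3SiOTf, Et3N, CH2Cl2, 0 °C) gives 4-farnesyl-2-(triisopropylsilyloxy)furan F1. Its Diels–Alder reaction with 7 (toluene, 60 °C) followed by Bu4NF work-up should give methyl 4-farnesyl-2,5-dihydroxybenzoate F2. The unchelated 5-hydroxyl is allylated (allyl bromide, K2CO3, acetone) to methyl 5-(allyloxy)-4-farnesyl-2-hydroxybenzoate F3. The ester-chelated 2-hydroxyl is then methylated (MeI, K2CO3, DMF, 50 °C) to methyl 5-(allyloxy)-4-farnesyl-2-methoxybenzoate F4. Deallylation (Pd(PPh3)4, morpholine, THF) returns to 9.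

2. Step 7. The chiral ion pair may discriminate the two enone faces poorly. Fallback, setting out from 11 and coming back at 14: auxiliary control replaces catalyst control. Transketalisation with (2R,4R)-pentane-2,4-diol (PPTS, benzene, 4 Å molecular sieves) gives the chiral spiroketal (2R,4R)-10-farnesyl-7-(hydroxymethyl)-2,4-dimethyl-1,5-dioxaspiro[5.5]undeca-7,10-dien-9-one F5. Epoxidation (tBuOOH, DBU, CH2Cl2, 0 °C) should occur anti to the axial methyl group and give the (1R,6S)-epoxide of F5 F6; the diol enantiomer is chosen to match this face. Acetylation (Ac2O, pyridine, DMAP) gives the acetate of F6 F7, and hydrolysis on Montmorillonite K10 returns to 14.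

3. Step 10. Hydride may attack the C-2 carbonyl, approach from the epoxide face, or reduce both carbonyls. Fallback, setting out from 12 and coming back at 15: internal hydride delivery replaces external steric control. Hydrolysis of 12 (Montmorillonite K10, wet CH2Cl2) gives (1R,6S)-1-farnesyl-4-(hydroxymethyl)-7-oxabicyclo[4.1.0]hept-3-ene-2,5-dione F8. Hydroxyl-directed reduction (Me4NBH(OAc)3, MeCN–AcOH, −30 °C) delivers hydride from the boron-bound primary hydroxyl to the neighbouring C-5 carbonyl and should give (1R,5R,6R)-1-farnesyl-5-hydroxy-4-(hydroxymethyl)-7-oxabicyclo[4.1.0]hept-3-en-2-one F9. Selective acetylation of the primary hydroxyl (AcCl, 2,4,6-collidine, CH2Cl2, −78 °C) returns to 15.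

**Further compounds**

F1 | step 3 | 4-farnesyl-2-(triisopropylsilyloxy)furan | CC(C)[Si](Oc1cc(C/C=C(\C)CC/C=C(\C)CCC=C(C)C)co1)(C(C)C)C(C)C
F2 | step 3 | methyl 4-farnesyl-2,5-dihydroxybenzoate | COC(=O)c1cc(O)c(C/C=C(\C)CC/C=C(\C)CCC=C(C)C)cc1O
F3 | step 3 | methyl 5-(allyloxy)-4-farnesyl-2-hydroxybenzoate | COC(=O)c1cc(OCC=C)c(C/C=C(\C)CC/C=C(\C)CCC=C(C)C)cc1O
F4 | step 3 | methyl 5-(allyloxy)-4-farnesyl-2-methoxybenzoate | COC(=O)c1cc(OCC=C)c(C/C=C(\C)CC/C=C(\C)CCC=C(C)C)cc1OC
F5 | step 7 | (2R,4R)-10-farnesyl-7-(hydroxymethyl)-2,4-dimethyl-1,5-dioxaspiro[5.5]undeca-7,10-dien-9-one | O=C1C=C(CO)C2(O[C@H](C)C[C@@H](C)O2)C=C1C/C=C(\C)CC/C=C(\C)CCC=C(C)C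
F6 | step 7 | (1R,6S)-epoxide of F5 (12 with the dimethyl ketal replaced by the (2R,4R)-pentane-2,4-diyl ketal) | OCC1=CC(=O)[C@]2(C/C=C(\C)CC/C=C(\C)CCC=C(C)C)O[C@@H]2C13O[C@H](C)C[C@@H](C)O3
F7 | step 7 | acetate of F6 | CC(=O)OCC1=CC(=O)[C@]2(C/C=C(\C)CC/C=C(\C)CCC=C(C)C)O[C@@H]2C13O[C@H](C)C[C@@H](C)O3
F8 | step 10 | (1R,6S)-1-farnesyl-4-(hydroxymethyl)-7-oxabicyclo[4.1.0]hept-3-ene-2,5-dione | OCC1=CC(=O)[C@]2(C/C=C(\C)CC/C=C(\C)CCC=C(C)C)O[C@@H]2C1=O
F9 | step 10 | (1R,5R,6R)-1-farnesyl-5-hydroxy-4-(hydroxymethyl)-7-oxabicyclo[4.1.0]hept-3-en-2-one | OCC1=CC(=O)[C@]2(C/C=C(\C)CC/C=C(\C)CCC=C(C)C)O[C@@H]2[C@@H]1O
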